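**Retrosynthetic overview**
- The target is the bis-angelate of a 6,11-dihydroxy-germacra-1(10)Z,4E-dien-12,8-olide; both esters are put on last.
- The ten-membered ring is closed last, at C5–C6, by an electrochemical nickel/chromium alkenylation of a C6 aldehyde; this sets C6.
- The γ-lactone ring is bought: 2-C-methyl-D-ribono-1,4-lactone supplies C8 and C11 with the correct absolute configuration.
- The sugar C3–O bond is replaced with retention by a C7–C6 bond (photochemical radical formylation equivalent), and C9–C10 is made by nickel-catalysed alkyl–alkenyl reductive coupling.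
- The C1–C5/C10 diene carrying both alkene geometries comes from pent-4-yn-1-ol (carboalumination, oxidation, Z-selective iodo-Wittig).

Assumption: germacrane numbering (lactone C12–O–C8, esters on C6 and C11) is used for positions, and 2-C-methyl-D-ribono-1,4-lactone and the known radical trap O-benzyl (phenylsulfonyl)formaldoxime are taken as purchasable.

**Step 1**
Reactants: 1 pent-4-yn-1-ol
Product: 3 (E)-5-bromo-4-methylpent-4-en-1-ol, via alkenylalane 2 (not isolated)
Conditions: AlMe3 (3 equiv), Cp2ZrCl2 (25 mol%), CH2Cl2, 0 → 23 °C; then NBS, THF, −30 °C; aq. HCl work-up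
Reagents that add atoms: trimethylaluminium, C[Al](C)C; N-bromosuccinimide, O=C1CCC(=O)N1Br
Why: Negishi zirconium-catalysed carboalumination adds methyl and aluminium syn across the terminal alkyne (methyl to the internal carbon), and bromodealumination with retention fixes the E-alkenyl bromide that becomes C4=C5.

**Step 2**
Reactants: 3 (E)-5-bromo-4-methylpent-4-en-1-ol
Product: 4 (E)-5-bromo-4-methylpent-4-enal
Conditions: Dess–Martin periodinane, CH2Cl2, 0 → 23 °C
Reagents that add atoms: none
Why: Dess–Martin oxidation takes the primary alcohol to the aldehyde under neutral conditions that leave the alkenyl bromide and its geometry untouched.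

**Step 3**
Reactants: 4 (E)-5-bromo-4-methylpent-4-enal
Product: 5 (2Z,6E)-7-bromo-2-iodo-6-methylhepta-2,6-diene
Conditions: EtPPh3I, n-BuLi, THF, 0 °C; I2, −78 °C; NaHMDS, −78 °C; then 4, −78 → −20 °C
Reagents that add atoms: ethyltriphenylphosphonium iodide, CC[P+](c1ccccc1)(c1ccccc1)c1ccccc1.[I-]; iodine, II
Why: the α-iodoethylidene Wittig olefination (Stork–Zhao type) is kinetically Z-selective, placing iodine cis to the chain, which fixes the later C1=C10 Z-geometry; the alkenyl bromide is inert to the ylide.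

**Step 4**
Reactants: 6 2-C-methyl-D-ribono-1,4-lactone
Product: 7 (3R,4R,5R)-3,4-dihydroxy-3-methyl-5-[(tosyloxy)methyl]oxolan-2-one
Conditions: TsCl (1.05 equiv), pyridine, −10 → 0 °C
Reagents that add atoms: p-toluenesulfonyl chloride, Cc1ccc(cc1)S(Cl)(=O)=O
Why: sulfonylation at low temperature discriminates the primary hydroxyl from the secondary and tertiary ones; no stereocentre is touched.

**Step 5**
Reactants: 7 (3R,4R,5R)-3,4-dihydroxy-3-methyl-5-[(tosyloxy)methyl]oxolan-2-one
Product: 8 (3R,4R,5R)-3-hydroxy-3-methyl-4-[(phenoxycarbonothioyl)oxy]-5-[(tosyloxy)methyl]oxolan-2-one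
Conditions: PhOC(S)Cl (1.1 equiv), pyridine, CH2Cl2, 0 °C
Reagents that add atoms: O-phenyl chlorothionoformate, S=C(Cl)Oc1ccccc1
Why: thioacylation goes to the only secondary hydroxyl because the tertiary α-hydroxy-lactone OH is hindered and deactivated; omitting DMAP and keeping 0 °C suppresses closure to the cyclic thionocarbonate.

**Step 6**
Reactants: 8 (3R,4R,5R)-3-hydroxy-3-methyl-4-[(phenoxycarbonothioyl)oxy]-5-[(tosyloxy)methyl]oxolan-2-one
Product: 9 (3R,4R,5S)-4-[(E)-(benzyloxyimino)methyl]-3-hydroxy-3-methyl-5-[(tosyloxy)methyl]oxolan-2-one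
Conditions: PhSO2CH=NOBn (2 equiv), Me3SnSnMe3 (1.2 equiv), benzene, hν (300 nm), 25 °C
Reagents that add atoms: O-benzyl (phenylsulfonyl)formaldoxime, O=S(=O)(/C=N/OCc1ccccc1)c1ccccc1
Why: photogenerated Me3Sn• cleaves the thionocarbonate C–O bond (Barton–McCombie-type radical generation) and the C7 radical adds to the sulfonyl oxime ether with loss of PhSO2• (radical formylation equivalent); attack occurs anti to the CH2OTs group on C8 and the methyl on C11, which sit on the same face, so the C7–C6 bond replaces the C–O bond with retention and C7 is set by the two purchased centres.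

**Step 7**
Reactants: 9 (3R,4R,5S)-4-[(E)-(benzyloxyimino)methyl]-3-hydroxy-3-methyl-5-[(tosyloxy)methyl]oxolan-2-one; 5 (2Z,6E)-7-bromo-2-iodo-6-methylhepta-2,6-diene
Product: 11 (3R,4R,5R)-4-[(E)-(benzyloxyimino)methyl]-5-[(2Z,6E)-7-bromo-2,6-dimethylhepta-2,6-dien-1-yl]-3-hydroxy-3-methyloxolan-2-one, via iodide 10 (not isolated)
Conditions: NaI (3 equiv), DMA, 70 °C; then 5 (1.5 equiv), NiBr2·glyme (10 mol%), 4,4′-di-tert-butyl-2,2′-bipyridine (10 mol%), Mn powder (3 equiv), DMA, 25 °C
Reagents that add atoms: sodium iodide, [Na+].[I-] (its iodine enters intermediate 10 only and leaves again as MnI2)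
Why: Finkelstein exchange followed by nickel-catalysed reductive cross-electrophile coupling, in which zerovalent nickel inserts into the C(sp2)–I bond much faster than into the C(sp2)–Br bond and captures the primary radical from 10; the radical pathway avoids β-elimination of the lactone oxygen, the Z-alkene is retained and no stereocentre is touched.

**Step 8**
Reactants: 11 (3R,4R,5R)-4-[(E)-(benzyloxyimino)methyl]-5-[(2Z,6E)-7-bromo-2,6-dimethylhepta-2,6-dien-1-yl]-3-hydroxy-3-methyloxolan-2-one
Product: 12 (2R,3R,4R)-2-[(2Z,6E)-7-bromo-2,6-dimethylhepta-2,6-dien-1-yl]-4-hydroxy-4-methyl-5-oxooxolane-3-carbaldehyde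
Conditions: 37% aq. HCHO, HCl (cat.), THF, 25 °C; used at once
Reagents that add atoms: formaldehyde, C=O
Why: acid-catalysed trans-oximation to formaldehyde releases the aldehyde just before ring closure; C7 already has the thermodynamically preferred configuration (trans to the C8 chain and to the C11 methyl), so enolisation cannot erode it.

**Step 9**
Reactants: 12 (2R,3R,4R)-2-[(2Z,6E)-7-bromo-2,6-dimethylhepta-2,6-dien-1-yl]-4-hydroxy-4-methyl-5-oxooxolane-3-carbaldehyde
Product: 13 (3R,3aR,4S,5E,9Z,11aR)-3,4-dihydroxy-3,6,10-trimethyl-3a,4,7,8,11,11a-hexahydrocyclodeca[b]furan-2(3H)-one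
Conditions: CrCl3 (20 mol%), NiCl2·glyme (5 mol%), 4,4′-di-tert-butyl-2,2′-bipyridine (5 mol%), Cp2ZrCl2 (1.5 equiv), LiCl, DMF, Al anode, Ni-foam cathode, undivided cell, constant current, 12 added over 10 h to 2 mM, 25 °C; aq. work-up
Reagents that add atoms: none
Why: Proposed new method: an intramolecular, ten-membered-ring version of the electrochemical nickel/chromium alkenylation of aldehydes, in which cathodic reduction of CrCl3 gives divalent chromium, zerovalent nickel inserts into the alkenyl C–Br bond with retention, transmetallation gives a trivalent alkenylchromium species that adds to the tethered aldehyde, Cp2ZrCl2 releases the chromium alkoxide for turnover and the aluminium anode supplies the electrons, while the slow cathodic generation of divalent chromium keeps the organochromium concentration minute and so favours ring closure over oligomerisation; the closest known reactions are the intermolecular electrochemical Nozaki–Hiyama–Kishi coupling of alkenyl bromides and the stoichiometric CrCl2/NiCl2 macrocyclisation to medium rings; C6 is expected to be set by the lactone stereocentres, the ring-closing transition state keeping H-6 inside the ring and antiperiplanar to H-7 with the chromium alkoxide on the periphery, which gives 6S.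

**Step 10**
Reactants: 13 (3R,3aR,4S,5E,9Z,11aR)-3,4-dihydroxy-3,6,10-trimethyl-3a,4,7,8,11,11a-hexahydrocyclodeca[b]furan-2(3H)-one
Product: 14 (3R,3aS,4S,5E,9Z,11aR)-3,6,10-trimethyl-2-oxo-2,3,3a,4,7,8,11,11a-octahydrocyclodeca[b]furan-3,4-diyl bis[(Z)-2-methylbut-2-enoate]
Conditions: angelic acid (6 equiv), 2,4,6-trichlorobenzoyl chloride (6 equiv), Et3N (7 equiv), toluene, 25 °C, 2 h; then 13, 85 °C
Reagents that add atoms: angelic acid, C/C=C(/C)C(=O)O
Why: Yamaguchi-type mixed-anhydride esterification acylates the secondary allylic and the tertiary α-hydroxy-lactone hydroxyls without a nucleophilic catalyst, so the Z-geometry of the angelate is not isomerised to the tiglate; no stereocentre is touched.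

**Compound list**
1 | pent-4-yn-1-ol | C#CCCCO | starting material
2 | dimethylaluminium (E)-5-(dimethylalumanyl)-4-methylpent-4-en-1-olate (alkenylalane) | C[Al](C)/C=C(\C)CCCO[Al](C)C | intermediate
3 | (E)-5-bromo-4-methylpent-4-en-1-ol | Br/C=C(\C)CCCO | intermediate
4 | (E)-5-bromo-4-methylpent-4-enal | Br/C=C(\C)CCC=O | intermediate
5 | (2Z,6E)-7-bromo-2-iodo-6-methylhepta-2,6-diene | Br/C=C(\C)CC/C=C(/C)I | intermediate
6 | 2-C-methyl-D-ribono-1,4-lactone, (3R,4R,5R)-3,4-dihydroxy-5-(hydroxymethyl)-3-methyloxolan-2-one | OC[C@H]1OC(=O)[C@](C)(O)[C@@H]1O | starting material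
7 | (3R,4R,5R)-3,4-dihydroxy-3-methyl-5-[(tosyloxy)methyl]oxolan-2-one | Cc1ccc(cc1)S(=O)(=O)OC[C@H]1OC(=O)[C@](C)(O)[C@@H]1O | intermediate
8 | (3R,4R,5R)-3-hydroxy-3-methyl-4-[(phenoxycarbonothioyl)oxy]-5-[(tosyloxy)methyl]oxolan-2-one | Cc1ccc(cc1)S(=O)(=O)OC[C@H]1OC(=O)[C@](C)(O)[C@@H]1OC(=S)Oc1ccccc1 | intermediate
9 | (3R,4R,5S)-4-[(E)-(benzyloxyimino)methyl]-3-hydroxy-3-methyl-5-[(tosyloxy)methyl]oxolan-2-one | Cc1ccc(cc1)S(=O)(=O)OC[C@H]1OC(=O)[C@](C)(O)[C@@H]1/C=N/OCc1ccccc1 | intermediate
10 | (3R,4R,5S)-4-[(E)-(benzyloxyimino)methyl]-3-hydroxy-5-(iodomethyl)-3-methyloxolan-2-one | IC[C@H]1OC(=O)[C@](C)(O)[C@@H]1/C=N/OCc1ccccc1 | intermediate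
11 | (3R,4R,5R)-4-[(E)-(benzyloxyimino)methyl]-5-[(2Z,6E)-7-bromo-2,6-dimethylhepta-2,6-dien-1-yl]-3-hydroxy-3-methyloxolan-2-one | Br/C=C(\C)CC/C=C(/C)C[C@H]1OC(=O)[C@](C)(O)[C@@H]1/C=N/OCc1ccccc1 | intermediate
12 | (2R,3R,4R)-2-[(2Z,6E)-7-bromo-2,6-dimethylhepta-2,6-dien-1-yl]-4-hydroxy-4-methyl-5-oxooxolane-3-carbaldehyde | Br/C=C(\C)CC/C=C(/C)C[C@H]1OC(=O)[C@](C)(O)[C@@H]1C=O | intermediate
13 | (3R,3aR,4S,5E,9Z,11aR)-3,4-dihydroxy-3,6,10-trimethyl-3a,4,7,8,11,11a-hexahydrocyclodeca[b]furan-2(3H)-one (germacrane numbering 6S,7R,8R,11R) | O[C@H]1/C=C(\C)CC/C=C(/C)C[C@H]2OC(=O)[C@](C)(O)[C@H]12 | intermediate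
14 | (3R,3aS,4S,5E,9Z,11aR)-3,6,10-trimethyl-2-oxo-2,3,3a,4,7,8,11,11a-octahydrocyclodeca[b]furan-3,4-diyl bis[(Z)-2-methylbut-2-enoate] | C/C=C(/C)C(=O)O[C@H]1/C=C(\C)CC/C=C(/C)C[C@H]2OC(=O)[C@](C)(OC(=O)/C(C)=C\C)[C@H]12 | target

**Step count and risks**
Total steps: 10. Longest linear sequence: 7 (steps 4–10 from 6; the branch 1 → 5 followed by steps 7–10 is also 7).

Most likely to fail:

Step 9 (the proposed new ring closure). The electrochemical alkenylation has not been run intramolecularly on a medium ring, and the C6 configuration rests on a conformational argument. The fallback sets out from 11 and comes back at 13. Copper-catalysed bromide–iodide exchange (CuI, N,N′-dimethylethylenediamine, NaI, dioxane, 110 °C) gives the alkenyl iodide oxime ether F1. Trans-oximation as in step 8 gives the iodo aldehyde F2. The ring is then closed by the classical stoichiometric Nozaki–Hiyama–Kishi macrocyclisation (CrCl2 10 equiv, NiCl2 1 mol%, DMSO/THF, 2 mM, 25 °C) to give 13.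

Step 7. The coupling must distinguish the alkenyl iodide from the alkenyl bromide, and the alkyl iodide carries a β-lactone oxygen. The fallback sets out from 9 and comes back at 11. Iodide 10 is isolated (NaI, acetone, reflux). Diene 5 is converted by iodine–magnesium exchange (iPrMgCl·LiCl, THF, 0 → 25 °C, alkenyl bromide untouched) into the alkenylmagnesium chloride F3. F3 (3 equiv) is coupled with 10 under copper catalysis (Li2CuCl4 5 mol%, THF/NMP, −20 °C, Kochi-type alkyl–alkenyl coupling), a polar pathway that replaces the reductive one.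

Step 10. Acylation of the tertiary hydroxyl may stall, or the angelate may isomerise to the tiglate on heating. The fallback sets out from 13 and comes back at 14. Both hydroxyls are esterified with 2-[bis(2,2,2-trifluoroethoxy)phosphoryl]propanoic acid (DCC, cat. DMAP, CH2Cl2; the phosphonoketene formed in situ also reaches the tertiary OH) to give the bis-phosphonate F4. A double Still–Gennari olefination (KHMDS, 18-crown-6, THF, −78 °C, then acetaldehyde) then builds both (Z)-2-methylbut-2-enoates in place.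

**Further compounds**
F1 | step 9 | (3R,4R,5R)-4-[(E)-(benzyloxyimino)methyl]-3-hydroxy-5-[(2Z,6E)-7-iodo-2,6-dimethylhepta-2,6-dien-1-yl]-3-methyloxolan-2-one | I/C=C(\C)CC/C=C(/C)C[C@H]1OC(=O)[C@](C)(O)[C@@H]1/C=N/OCc1ccccc1
F2 | step 9 | (2R,3R,4R)-4-hydroxy-2-[(2Z,6E)-7-iodo-2,6-dimethylhepta-2,6-dien-1-yl]-4-methyl-5-oxooxolane-3-carbaldehyde | I/C=C(\C)CC/C=C(/C)C[C@H]1OC(=O)[C@](C)(O)[C@@H]1C=O
F3 | step 7 | [(2Z,6E)-7-bromo-6-methylhepta-2,6-dien-2-yl]magnesium chloride (LiCl complex) | Br/C=C(\C)CC/C=C(/C)[Mg]Cl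
F4 | step 10 | (3R,3aS,4S,5E,9Z,11aR)-3,6,10-trimethyl-2-oxo-2,3,3a,4,7,8,11,11a-octahydrocyclodeca[b]furan-3,4-diyl bis{2-[bis(2,2,2-trifluoroethoxy)phosphoryl]propanoate} (mixture at the two phosphonate α-carbons) | CC(C(=O)O[C@H]1/C=C(\C)CC/C=C(/C)C[C@H]2OC(=O)[C@](C)(OC(=O)C(C)P(=O)(OCC(F)(F)F)OCC(F)(F)F)[C@H]12)P(=O)(OCC(F)(F)F)OCC(F)(F)F
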